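Ring-A locants: O1, C2 (OCH), C3 (fusion CH), C4 (CH–isobutenyl); CQ becomes CMe2; suffix B marks quinolone B. Everything rests on cutting pyran ring B (O4B–CQ–C2–C3–C3B=C4B) into 4-hydroxy-1-methylquinolin-2(1H)-one, reacting through C3B and O4B, and an enoyl unit C3=C2–CQ(=O) whose α-carbon C2 already carries O1 of ring A. The feature exploited is the C3B/O4B 1,3-dinucleophile of quinolone B flanking the chain C3–C2–CQ, whose C3–C2 bond is the fusion with ring A. One oxidative carbene-catalysed annulation forms C3–C3B and CQ–O4B, closes ring B as a δ-lactone and sets C3 and C2 from C4. Its precursor is the enantiopure 4-isobutenyl-4H-pyrano[3,2-c]quinoline-2-carbaldehyde.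

Key step: step 5

Assumption: the quinidine-derived squaramide is taken to deliver the (4S)-hemiketal (the 4R series after dehydration, by a change of CIP ranking only); should it favour the mirror image, its quinine-derived pseudoenantiomer is used in its place.

Step 1
Reactants: 1 3-methylbut-2-enal; 2 ethyl 2-oxo-3-(triphenyl-λ5-phosphanylidene)propanoate
Product: 3 ethyl (3E)-6-methyl-2-oxohepta-3,5-dienoate
Conditions: PhMe, 90 °C
Reagents that add atoms: none
Why: Wittig olefination with a ketone-stabilised ylide should give the E-enone selectively under neutral conditions, which avoid γ-deprotonation of the enal.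

Step 2
Reactants: 3 ethyl (3E)-6-methyl-2-oxohepta-3,5-dienoate; 4 4-hydroxy-1-methylquinolin-2(1H)-one
Product: 6 ethyl (4R)-6-methyl-4-(2-methylprop-1-en-1-yl)-5-oxo-5,6-dihydro-4H-pyrano[3,2-c]quinoline-2-carboxylate, via hemiketal 5 (not isolated)
Conditions: quinidine-derived 3,5-bis(trifluoromethyl)phenyl squaramide (5 mol%), CH2Cl2, 0 °C to rt; then TsOH·H2O (20 mol%), 4 Å molecular sieves, rt
Reagents that add atoms: none
Why: Asymmetric Michael addition–hemiketalisation followed by acid-catalysed dehydration: the bifunctional squaramide binds the 1,2-dicarbonyl of 3 and the quinolonate of 4 so that C3 of 4 adds to one face of the β-carbon (the fully substituted δ-carbon disfavours 1,6-addition), which sets C4, and loss of water from hemiketal 5 gives the conjugated enol ether ester without touching C4.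

Step 3
Reactants: 6 ethyl (4R)-6-methyl-4-(2-methylprop-1-en-1-yl)-5-oxo-5,6-dihydro-4H-pyrano[3,2-c]quinoline-2-carboxylate
Product: 7 (4R)-2-(hydroxymethyl)-6-methyl-4-(2-methylprop-1-en-1-yl)-4,6-dihydro-5H-pyrano[3,2-c]quinolin-5-one
Conditions: i-Bu2AlH (3 equiv), CH2Cl2, −78 °C; aq. KNaC4H4O6 (potassium sodium tartrate)
Reagents that add atoms: none
Why: Ester reduction by i-Bu2AlH at low temperature should give the primary allylic alcohol by 1,2-delivery of hydride, the aromatic 2-quinolone lactam and the trisubstituted alkene being inert.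

Step 4
Reactants: 7 (4R)-2-(hydroxymethyl)-6-methyl-4-(2-methylprop-1-en-1-yl)-4,6-dihydro-5H-pyrano[3,2-c]quinolin-5-one
Product: 8 (4R)-6-methyl-4-(2-methylprop-1-en-1-yl)-5-oxo-5,6-dihydro-4H-pyrano[3,2-c]quinoline-2-carbaldehyde
Conditions: activated MnO2 (15 equiv), CH2Cl2, rt
Reagents that add atoms: none
Why: MnO2 oxidation of an allylic alcohol is selective and neutral, so that the base-sensitive C4–H (γ to the new aldehyde) should keep its configuration.

Step 5
Reactants: 8 (4R)-6-methyl-4-(2-methylprop-1-en-1-yl)-5-oxo-5,6-dihydro-4H-pyrano[3,2-c]quinoline-2-carbaldehyde; 4 4-hydroxy-1-methylquinolin-2(1H)-one (1.2 equiv)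
Product: 11 cis-fused hexacyclic δ-lactone (2S,3S,4R), via enoyl azolium 9 (not isolated), via saturated acyl azolium 10 (not isolated)
Conditions: 2-mesityl-6,7-dihydro-5H-pyrrolo[2,1-c][1,2,4]triazol-2-ium chloride (10 mol%), DBU (0.3 equiv), 3,3′,5,5′-tetra-tert-butyldiphenoquinone (1.2 equiv), 4 Å molecular sieves, THF, rt
Reagents that add atoms: none
Why: Proposed new method: the carbene adds to the aldehyde of 8, the Breslow intermediate is oxidised by the diphenoquinone to the α-alkoxy enoyl azolium 9, C3B of the quinolonate of 4 adds to its β-carbon (pyran C3), the resulting azolium enol is protonated at C2 to give 10, and O4B then acylates with release of the carbene. The closest known reaction type is the oxidative carbene-catalysed [3+3] annulation of enals with 1,3-dicarbonyls, 4-hydroxycoumarins and 4-hydroxyquinolones to dihydropyranones; what is unproven is an enal whose α-carbon carries a ring oxygen and whose α,β-bond lies in that ring, and here the ring oxygen is a vinylogous ester oxygen of quinolone A, so it should donate little and leave the β-carbon electrophilic. Ring B closes as a δ-lactone by 6-exo-trig attack of O4B on the acyl azolium carbonyl CQ. The new C3 centre is controlled by the C4 stereocentre: allylic strain against the C5 carbonyl holds the isobutenyl group pseudoaxial, so the nucleophile should enter the opposite face and the two groups end up trans. The C2 centre is controlled thermodynamically: with the C3 substituent axial only an equatorial acyl group at C2 can reach O4B, and both the azolium enol and the α-position of the lactone can equilibrate to this cis fusion. The step needs O4B- over O2B-acylation and conjugate over direct addition, the first secured by retention of the 2-quinolone amide, the second by the reversibility of O-acylation of so acidic an enol under carbene catalysis, while the quinolone-buffered base should spare the C4–H.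

Step 6
Reactants: 11 cis-fused hexacyclic δ-lactone (2S,3S,4R)
Product: 12 (2S,3S,4R)-3-(4-hydroxy-1-methyl-2-oxo-1,2-dihydroquinolin-3-yl)-2-(2-hydroxypropan-2-yl)-6-methyl-4-(2-methylprop-1-en-1-yl)-2,3,4,6-tetrahydro-5H-pyrano[3,2-c]quinolin-5-one
Conditions: MeLi (5 equiv), CeCl3 (5.5 equiv), THF, −78 to −40 °C; aq. NH4Cl
Reagents that add atoms: methyllithium, [Li]C
Why: Twofold organocerium addition to a lactone: the first methyl opens the aryl-ester-type lactone to the methyl ketone and the quinolonate, the second gives the tertiary alkoxide, and the low basicity of MeCeCl2 should leave the α-stereocentre C2 untouched.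

Step 7
Reactants: 12 (2S,3S,4R)-3-(4-hydroxy-1-methyl-2-oxo-1,2-dihydroquinolin-3-yl)-2-(2-hydroxypropan-2-yl)-6-methyl-4-(2-methylprop-1-en-1-yl)-2,3,4,6-tetrahydro-5H-pyrano[3,2-c]quinolin-5-one
Product: 13 3-[(2S,3S,4R)-2-(2-hydroxypropan-2-yl)-6-methyl-4-(2-methylprop-1-en-1-yl)-5-oxo-3,4,5,6-tetrahydro-2H-pyrano[3,2-c]quinolin-3-yl]-1-methyl-2-oxo-1,2-dihydroquinolin-4-yl trifluoromethanesulfonate
Conditions: PhNTf2 (1.2 equiv), Et3N (2 equiv), DMAP (10 mol%), CH2Cl2, 0 °C to rt
Reagents that add atoms: N-phenylbis(trifluoromethanesulfonimide), O=S(=O)(N(c1ccccc1)S(=O)(=O)C(F)(F)F)C(F)(F)F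
Why: O-Sulfonylation of an enol: only the acidic 4-hydroxyquinolone OH is deprotonated by Et3N and triflated by PhNTf2 (at O4B, keeping the 2-quinolone amide), the tertiary alcohol being inert to this mild reagent.

Step 8
Reactants: 13 3-[(2S,3S,4R)-2-(2-hydroxypropan-2-yl)-6-methyl-4-(2-methylprop-1-en-1-yl)-5-oxo-3,4,5,6-tetrahydro-2H-pyrano[3,2-c]quinolin-3-yl]-1-methyl-2-oxo-1,2-dihydroquinolin-4-yl trifluoromethanesulfonate
Product: 14 target CNP0107253.2 (2S,3S,4R)
Conditions: NaH (1.5 equiv), THF, 0 °C to rt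
Reagents that add atoms: none
Why: Intramolecular addition–elimination (SNAr-type vinylogous acyl substitution) of the tertiary alkoxide at C4B of the 4-triflyloxy-2-quinolone should re-close ring B through a six-membered transition state, because the cis relationship of the C2 and C3 substituents set in step 5 holds the two ends together and no stereocentre is involved.

Compound list
1 | 3-methylbut-2-enal | CC(C)=CC=O | starting material
2 | ethyl 2-oxo-3-(triphenyl-λ5-phosphanylidene)propanoate | CCOC(=O)C(=O)C=P(c1ccccc1)(c1ccccc1)c1ccccc1 | starting material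
3 | ethyl (3E)-6-methyl-2-oxohepta-3,5-dienoate | CCOC(=O)C(=O)/C=C/C=C(C)C | intermediate
4 | 4-hydroxy-1-methylquinolin-2(1H)-one | Cn1c(=O)cc(O)c2ccccc21 | starting material
5 | ethyl (4S)-2-hydroxy-6-methyl-4-(2-methylprop-1-en-1-yl)-5-oxo-3,4,5,6-tetrahydro-2H-pyrano[3,2-c]quinoline-2-carboxylate (both C2 epimers, in equilibrium with the open keto ester) | CC(C)=C[C@@H]1CC(O)(C(=O)OCC)Oc2c1c(=O)n(C)c1ccccc21 | intermediate
6 | ethyl (4R)-6-methyl-4-(2-methylprop-1-en-1-yl)-5-oxo-5,6-dihydro-4H-pyrano[3,2-c]quinoline-2-carboxylate | CC(C)=C[C@@H]1C=C(C(=O)OCC)Oc2c1c(=O)n(C)c1ccccc21 | intermediate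
7 | (4R)-2-(hydroxymethyl)-6-methyl-4-(2-methylprop-1-en-1-yl)-4,6-dihydro-5H-pyrano[3,2-c]quinolin-5-one | CC(C)=C[C@@H]1C=C(CO)Oc2c1c(=O)n(C)c1ccccc21 | intermediate
8 | (4R)-6-methyl-4-(2-methylprop-1-en-1-yl)-5-oxo-5,6-dihydro-4H-pyrano[3,2-c]quinoline-2-carbaldehyde | CC(C)=C[C@@H]1C=C(C=O)Oc2c1c(=O)n(C)c1ccccc21 | intermediate
9 | enoyl azolium: the acyl group of 8 (CQ=O) bonded to C3 of the 2-mesityl-6,7-dihydro-5H-pyrrolo[2,1-c][1,2,4]triazol-2-ium catalyst, 4R | CC(C)=C[C@@H]1C=C(Oc2c1c(=O)n(C)c1ccccc21)C(=O)c1n2CCCc2n[n+]1-c1c(C)cc(C)cc1C | intermediate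
10 | saturated acyl azolium: (2S,3S,4R)-tetrahydropyranoquinolinone carrying the 4-hydroxy-1-methyl-2-oxoquinolin-3-yl group at C3 and the triazolium-bound acyl group at C2 | CC(C)=C[C@H]1c2c(c3ccccc3n(C)c2=O)O[C@H](C(=O)c2n3CCCc3n[n+]2-c2c(C)cc(C)cc2C)[C@@H]1c1c(O)c2ccccc2n(C)c1=O | intermediate
11 | cis-fused hexacyclic δ-lactone, (2S,3S,4R) in ring-A locants: 6-methyl-4-(2-methylprop-1-en-1-yl)-2,3,4,6-tetrahydro-5H-pyrano[3,2-c]quinolin-5-one whose C3 is bonded to C3B of a second 1-methylquinolin-2(1H)-one and whose C2 bears the carbonyl carbon CQ esterified by O4B; H2 and H3 cis, H3 and H4 trans | CC(C)=C[C@H]1c2c(c3ccccc3n(C)c2=O)O[C@H]2[C@@H]1c1c(c3ccccc3n(C)c1=O)OC2=O | intermediate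
12 | (2S,3S,4R)-3-(4-hydroxy-1-methyl-2-oxo-1,2-dihydroquinolin-3-yl)-2-(2-hydroxypropan-2-yl)-6-methyl-4-(2-methylprop-1-en-1-yl)-2,3,4,6-tetrahydro-5H-pyrano[3,2-c]quinolin-5-one | CC(C)=C[C@H]1c2c(c3ccccc3n(C)c2=O)O[C@H](C(C)(C)O)[C@@H]1c1c(O)c2ccccc2n(C)c1=O | intermediate
13 | 3-[(2S,3S,4R)-2-(2-hydroxypropan-2-yl)-6-methyl-4-(2-methylprop-1-en-1-yl)-5-oxo-3,4,5,6-tetrahydro-2H-pyrano[3,2-c]quinolin-3-yl]-1-methyl-2-oxo-1,2-dihydroquinolin-4-yl trifluoromethanesulfonate | CC(C)=C[C@H]1c2c(c3ccccc3n(C)c2=O)O[C@H](C(C)(C)O)[C@@H]1c1c(OS(=O)(=O)C(F)(F)F)c2ccccc2n(C)c1=O | intermediate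
14 | CNP0107253.2: as 11 but with CQ = C(CH3)2 bonded to O4B (cis-fused bis-pyranoquinolinone, (2S,3S,4R) in ring-A locants) | CC(C)=C[C@H]1c2c(c3ccccc3n(C)c2=O)O[C@H]2[C@@H]1c1c(c3ccccc3n(C)c1=O)OC2(C)C | target

Total step count: 8
Longest linear sequence: 8 steps (1 and 2 to 14; quinolone 4 enters in steps 2 and 5)

Steps most likely to fail

1. Step 5. The enoyl azolium, whose β-carbon is deactivated by the ring oxygen on the α-carbon, may undergo conjugate addition too slowly. The reaction could then stall at O-acylation of the quinolone, or the azolium could be deprotonated at the doubly allylic C4 with loss of configuration. The fallback uses known chemistry, sets out from alcohol 7 and comes back at lactone 11. Mitsunobu etherification of 7 with 4 (PPh3, DIAD, THF) should give the (4R)-2-[(1-methyl-2-oxoquinolin-4-yl)oxymethyl] ether F1. Thermal aromatic Claisen rearrangement (PhMe, 110–130 °C) should move the allyl unit to C3B, with bond formation at C3 anti to the isobutenyl group, and give the (3S,4R)-2-methylidene enol ether F2. Hydroboration with 9-BBN and oxidation (NaBO3·4H2O) should give the (2S,3S,4R)-2-hydroxymethyl compound F3, with hydrogen delivered to C2 anti to the quinolonyl group. Parikh–Doering oxidation (SO3·pyridine, DMSO, Et3N) should give the lactol F4, since the hydroxy aldehyde closes onto O4B as it forms. Ag2CO3 on Celite (PhMe, reflux) should oxidise the lactol to 11.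

2. Step 8. Attack of the hindered tertiary alkoxide at C4B may be slow, so that cleavage of the S–O bond of the triflate (return to 12) or dehydration of the carbinol competes. The fallback sets out from lactone 11 and comes back at 14. One equivalent of MeCeCl2 (MeLi, CeCl3, THF, −78 °C) should stop at the cyclic methyl hemiketal F5, a ring-closed methyl ketone of the warfarin type. AlMe3 with TMSOTf (CH2Cl2, −78 to 0 °C) should ionise it to the cyclic oxocarbenium ion and deliver the second methyl group to CQ. In this variant the O4B–CQ bond made in step 5 is never broken, and the last bond formed is CQ–CH3 instead of C4B–O.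

3. Step 2. Facial discrimination by the squaramide may be lower for an alkenyl-substituted acceptor than for the usual aryl ones, and the sense of induction is assumed. The fallback sets out from 3 and 4 and comes back at 6. DABCO-catalysed racemic Michael addition–hemiketalisation should give hemiketal 5 together with its enantiomer, the (4R)-hemiketal F6. Dehydration as in step 2 should give ester 6 together with its enantiomer, the (4S)-ester F7. Preparative chromatography on a chiral stationary phase separates the two, so that the absolute configuration comes from a resolution and not from the catalyst.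

Further compounds
F1 | step 5 | (4R)-6-methyl-2-{[(1-methyl-2-oxo-1,2-dihydroquinolin-4-yl)oxy]methyl}-4-(2-methylprop-1-en-1-yl)-4,6-dihydro-5H-pyrano[3,2-c]quinolin-5-one | CC(C)=C[C@@H]1C=C(COc2cc(=O)n(C)c3ccccc23)Oc2c1c(=O)n(C)c1ccccc21
F2 | step 5 | (3S,4R)-3-(4-hydroxy-1-methyl-2-oxo-1,2-dihydroquinolin-3-yl)-6-methyl-2-methylidene-4-(2-methylprop-1-en-1-yl)-2,3,4,6-tetrahydro-5H-pyrano[3,2-c]quinolin-5-one | CC(C)=C[C@H]1c2c(c3ccccc3n(C)c2=O)OC(=C)[C@@H]1c1c(O)c2ccccc2n(C)c1=O
F3 | step 5 | (2S,3S,4R)-3-(4-hydroxy-1-methyl-2-oxo-1,2-dihydroquinolin-3-yl)-2-(hydroxymethyl)-6-methyl-4-(2-methylprop-1-en-1-yl)-2,3,4,6-tetrahydro-5H-pyrano[3,2-c]quinolin-5-one | CC(C)=C[C@H]1c2c(c3ccccc3n(C)c2=O)O[C@H](CO)[C@@H]1c1c(O)c2ccccc2n(C)c1=O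
F4 | step 5 | (2S,3S,4R)-lactol: compound 11 with CQ as CH(OH) (both epimers at CQ) | CC(C)=C[C@H]1c2c(c3ccccc3n(C)c2=O)O[C@H]2[C@@H]1c1c(c3ccccc3n(C)c1=O)OC2O
F5 | step 8 | (2S,3S,4R)-methyl hemiketal: compound 11 with CQ as C(OH)CH3 (both epimers at CQ) | CC(C)=C[C@H]1c2c(c3ccccc3n(C)c2=O)O[C@H]2[C@@H]1c1c(c3ccccc3n(C)c1=O)OC2(C)O
F6 | step 2 | ethyl (4R)-2-hydroxy-6-methyl-4-(2-methylprop-1-en-1-yl)-5-oxo-3,4,5,6-tetrahydro-2H-pyrano[3,2-c]quinoline-2-carboxylate (enantiomer of 5) | CC(C)=C[C@H]1CC(O)(C(=O)OCC)Oc2c1c(=O)n(C)c1ccccc21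
F7 | step 2 | ethyl (4S)-6-methyl-4-(2-methylprop-1-en-1-yl)-5-oxo-5,6-dihydro-4H-pyrano[3,2-c]quinoline-2-carboxylate (enantiomer of 6) | CC(C)=C[C@H]1C=C(C(=O)OCC)Oc2c1c(=O)n(C)c1ccccc21
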